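Readings and results were computed from invented constants; noise was put on by code.

The time of reading comes first: is 15 d long enough for the flask charged with 0.25 M of substrate to have come to rest, and at what level?

in all of them: gas 13 mM (held)
- south: substrate 0.12 M; run made earlier
- north: substrate 0.50 M; run made earlier
- flask: substrate 0.25 M; time 15 d

| run | time / d | product / % | intermediate A / % | substrate / % |
|---|---|---|---|---|
| south | 1.04 | 84.5 | 4.7 | 6.8 |
| south | 3.00 | 93.5 | 2.3 | 2.8 |
| south | 6.00 | 93.5 | 1.7 | 2.5 |
| south | 10.0 | 93.4 | 2.2 | 3.1 |
| north | 1.04 | 86.9 | 4.1 | 5.3 |
| north | 3.00 | 97.8 | 0.6 | 1.0 |
| north | 6.00 | 97.7 | 1.0 | 1.1 |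
| north | 10.0 | 98.1 | 0.9 | 0.7 |

(scatter of a reading: 0.3 percentage points)

- for product the crystals are counted in
- as a solid, counted per litre of solution: crystals
- at the start none of partner is dissolved
- candidate steps: substrate <-> intermediate A; substrate <-> intermediate B; intermediate A <-> intermediate C; intermediate A <-> product; gas <-> partner; crystals <-> product
- the reaction counts as stopped when no species that holds the substrate changes by six tenths of a point or more over the second half of the time

1. at 15 d, what has stopped the reaction, if anything has (it is still moving / forward and back rates have come level)
2. amount of product at 15 d, in percent of the substrate charged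
3. amount of intermediate A at 15 d, in percent of the substrate charged

How many settling times fit into the reading? At 1.04 d the south run's product stood 9 percentage points short of its plateau of 93.5 %, which gives a halving time of that gap of T = 0.308 d. If the flask settles like the south run, its 15 d holds 48.7 such halvings, so the level is the question, not the time.

Does the level in percent stay the same whatever the charge? No. From 3.00 d on, the south run holds a mean share s = 2.07 % of intermediate A, which is 2.48 mM. The north run, charged 4.17 times as much, holds 4.17 mM, which is 1.68 times as much.

What caps it? My reading, since the north run's intermediate A grew less than its charge, is crystals in the north run: they hold dissolved product at its solubility limit, and intermediate A stays in balance with that. I call this reading the ceiling X*, the concentration of intermediate A standing over crystals. For a flask at rest with gas held at 13 mM, my rule is that the share of intermediate A is the smaller of s and X* divided by the charge.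

And the flask? X* over 0.25 M gives 1.67 %, below s, so I expect crystals there.

The forecast is a little lower on intermediate A: 1.5 % (1.1 % to 1.9 %), with product 95.6 % (94.8 % to 96.4 %) and the end given as forward and back rates have come level. Its ground for the flask: “it should crystallise too”.

The flask gives 95.3 % product and 1.60 % intermediate A at 15 d: forward and back rates have come level.

    substrate ⇌ intermediate A (K = 0.920, k = 0.00570 min⁻¹)
    substrate ⇌ intermediate B (K = 0.390, k = 0.0270 min⁻¹)
    intermediate A ⇌ intermediate C (K = 0.410, k = 0.0580 min⁻¹)
    intermediate A ⇌ product (K = 40.0, k = 0.00610 min⁻¹)
    gas ⇌ partner, rate k5*(csat - [partner]) (kL = 0.160 min⁻¹)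
    crystals ⇌ product, rate k6*(cs6 - [product]) while solid is left; crystals form when [product] > cs6 (solubility = 0.160 M, k = 0.270 min⁻¹)

In the flask at 15.0 d, 31.3 % of the charge stands as crystals, and intermediate A stands at 1.60 % beside the ceiling share of 1.67 %. The neighbour charged with 0.15 M goes through the same rule: its ceiling share, 2.78 %, lies above s, so the rule gives it the south share, 2.07 %, and no crystals. That neighbour stands at 2.33 % intermediate A and 93.2 % product at 15.0 d, with crystals at 0 %.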